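**An easy step.** Take each reading from one: what remains is the unmade fraction of the charge, the part that is not target, and you follow its logarithm.

| flask | substrate | partner | temperature | remark | time |
|---|---|---|---|---|---|
| north-east | 20 mM | 1.1 equiv | 60 °C | run made earlier |  |
| north | 20 mM | 1.7 equiv | 60 °C | run made earlier |  |
| Thursday's | 20 mM | 1.10 equiv (fed, over 1.5 min) | 60 °C | all else is in the flask from the start; the feed brings no volume worth counting | 2.0 min |
| Saturday's | 20 mM | 1.10 equiv | 60 °C | everything together at the start | 2.0 min |
| Monday's | 20 mM | 1.10 equiv (fed, over 1.5 min) |  | the addition at 30 °C, then warmed to 60 °C; the feed brings no volume worth counting | 2.0 min |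
| Wednesday's | 20 mM | 1.10 equiv |  | everything together at the start at 30 °C, warmed to 60 °C at 1.5 min | 2.0 min |
| Tuesday's | 20 mM (fed, over 1.5 min) | 1.10 equiv | 60 °C | all else is in the flask from the start; the feed brings no volume worth counting | 2.0 min |

| run | time / s | target / % |
|---|---|---|
| north-east | 30.0 | 5.4 |
| north-east | 60.0 | 18.1 |
| north-east | 90.0 | 31.8 |
| north-east | 120 | 41.4 |
| north | 10.0 | 1.5 |
| north | 12.0 | 0 |

(scatter of a reading: 1 percentage point)

- the earlier runs do not show what temperature does; that part of a forecast is a guess

- the flask that comes out highest in amount of target, in percent of the substrate charged, or "all alike" when all lie within 1.5 percentage points (Thursday's / Saturday's / Monday's / Wednesday's / Tuesday's / all alike)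
- target at the end, in percent of the substrate charged, Thursday's
- target at the end, in percent of the substrate charged, Saturday's
- target at the end, in percent of the substrate charged, Monday's
- target at the end, in percent of the substrate charged, Wednesday's
- target at the end, in percent of the substrate charged, Tuesday's

**The pace.** In the north-east run the unmade fraction falls at 0.111 min⁻¹ up to 30.0 s. From there to 120 s its logarithm falls at 0.319 min⁻¹; call this the unmade pace. The start therefore runs at a third of that pace. The last interval reads 0.303 min⁻¹, a factor of 0.950, which the scatter of the readings cannot tell from one.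

**The delay.** The slow start adds up to a delay, the induction period, of 19.6 s. The north run stops at 12.0 s, earlier than the delay read from the north-east run, so it gives no pace. After the delay, in my reckoning, the unmade fraction is the exponential of minus the pace times the heated time beyond the delay.

**My reckoning.** Saturday's repeats the north-east recipe, so its unmade fraction is 0.586, or 41.4% target. Monday's and Wednesday's get 30.0 s of heat. Guessing that the cold stretch makes no target, each ends with 0.946 unmade, or 5.40% target.

**The forecast.** It names Saturday's as highest, with Thursday's 26%, Saturday's 42%, Monday's 10%, Wednesday's 12% and Tuesday's 28%. For the cold flasks it says: “I guessed the rates fall about eightfold”. There my figure is lower than its figures.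

**The flasks.** Saturday's comes out highest at 40.5%, with Thursday's 37.1%, Tuesday's 23.7%, Wednesday's 6.71% and Monday's 6.37%.

    substrate → open intermediate (k = 0.0110 s⁻¹, Ea = 102 kJ mol⁻¹)
    partner → second intermediate (k = 0.0280 s⁻¹, Ea = 87.0 kJ mol⁻¹)
    open intermediate + second intermediate → target (k = 2.20 M⁻¹ s⁻¹, Ea = 37.0 kJ mol⁻¹)
    2 second intermediate → homo product (k = 0.500 M⁻¹ s⁻¹, Ea = 58.0 kJ mol⁻¹)
    substrate ⇌ dormant form (K = 0.310, k = 0.0310 s⁻¹, Ea = 86.0 kJ mol⁻¹, ΔH = −37.0 kJ mol⁻¹)
    (constants at 60 °C)

**The neighbour.** Monday's held 0.0381% target at 1.50 min and ended 93.6% unmade, against the reckoned 94.6%. Now charge Monday's recipe with 5.0 mM of substrate. The unmade pace and the delay contain no charge, so the reckoning again gives 94.6% unmade. That flask ends at 98.0% unmade, with 2.02% target. Its substrate left is 57%, the same as Monday's 57%, and its open intermediate stands at 22.6%, against Monday's 18.2%.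

The data come from a simulation for substances that don't exist; noise was put on by code.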